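**Strategy**

The oxolane ring is disconnected at C3–C4 and O1–C5. Both bonds form in one flask when the mono-ester of a C2-symmetric (1R,4R)-(E)-1,4-diaryl-but-2-ene-1,4-diol with the 3-arylpropanoic acid undergoes an Ireland–Claisen rearrangement. The sacrificed carbinol passes its chirality to the vicinal C3/C4 pair through a chair, the (Z)-ketene acetal sets C3/C4 cis, and the surviving C2 hydroxyl closes the lactone on C5. The step exploits the fact that C5 (ring CH2–O) and the C3 hydroxymethyl carbon flank the C3–C4 bond as a latent γ,δ-unsaturated acid: C5 is carried as the lactone carbonyl, the hydroxymethyl as a styryl group.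

Key step: step 8

Remark on the chemistry (assumption): O1 and C2–C5 are the oxolane atoms of the target (C2 aryl, C3 hydroxymethyl, C4 arylmethyl, C5 ring CH2). Compounds 1, 2, 6 and 7 are taken as commercial.

**Route**

Step 1
Reactants: 1 3,4,5-trimethoxybenzaldehyde; 2 vinylmagnesium bromide (CH2=CHMgBr)
Product: 3 rac-1-(3,4,5-trimethoxyphenyl)prop-2-en-1-ol
Conditions: CH2=CHMgBr, THF, −78 → 0 °C; aq. NH4Cl
Reagents that add atoms: none
Why: Grignard 1,2-addition of the vinyl nucleophile to the aryl aldehyde; the new carbinol centre is formed racemic and is resolved in step 2.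

Step 2
Reactants: 3 rac-1-(3,4,5-trimethoxyphenyl)prop-2-en-1-ol
Product: 4 (R)-1-(3,4,5-trimethoxyphenyl)prop-2-en-1-ol
Conditions: Ti(OiPr)4, D-(−)-diisopropyl tartrate, tBuOOH (0.6 equiv), 4 Å molecular sieves, CH2Cl2, −20 °C
Reagents that add atoms: none
Why: Sharpless kinetic resolution: with the D-(−)-tartrate the titanium–tartrate–peroxide complex should epoxidise the (S)-enantiomer much faster (oxygen is delivered to the face on which the carbinol hydrogen, not the aryl group, lies), so the unreacted alcohol should be the (R)-enantiomer that becomes C2.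

Step 3
Reactants: 4 (R)-1-(3,4,5-trimethoxyphenyl)prop-2-en-1-ol (two molecules)
Product: 5 (1R,4R,2E)-1,4-bis(3,4,5-trimethoxyphenyl)but-2-ene-1,4-diol
Conditions: second-generation Hoveyda–Grubbs catalyst RuCl2(H2IMes)(=CH-C6H4-2-OiPr) (5 mol%), 1,4-benzoquinone (10 mol%), CH2Cl2, 40 °C, argon sweep
Reagents that add atoms: none
Why: Olefin self-metathesis of a monosubstituted alkene, driven by loss of ethylene, should give the thermodynamically preferred (E)-alkene; the carbinol centres are untouched, so (R)-4 gives the C2-symmetric (1R,4R)-diol, and any (S)-4 present should end largely in the separable meso diol.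

Step 4
Reactants: 6 3-hydroxy-4,5-dimethoxybenzaldehyde; 7 malonic acid
Product: 9 (E)-3-(3-hydroxy-4,5-dimethoxyphenyl)prop-2-enoic acid, via arylidenemalonic acid 8 (not isolated)
Conditions: pyridine, piperidine (cat.), 90 °C; aq. HCl
Reagents that add atoms: none
Why: Knoevenagel–Doebner condensation: the arylidenemalonic acid loses CO2 in hot pyridine to give the (E)-cinnamic acid, and the free phenol is tolerated.

Step 5
Reactants: 9 (E)-3-(3-hydroxy-4,5-dimethoxyphenyl)prop-2-enoic acid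
Product: 10 3-(3-hydroxy-4,5-dimethoxyphenyl)propanoic acid
Conditions: H2 (1 atm), Pd/C (10% palladium on carbon), EtOAc/MeOH, rt
Reagents that add atoms: none
Why: Heterogeneous hydrogenation of the conjugated C=C; arene, acid and phenol are untouched.

Step 6
Reactants: 10 3-(3-hydroxy-4,5-dimethoxyphenyl)propanoic acid
Product: 12 3-[3-(tert-butyldimethylsilyloxy)-4,5-dimethoxyphenyl]propanoic acid, via bis-silyl compound 11 (not isolated)
Conditions: tBuMe2SiCl (2.5 equiv), imidazole, DMF, rt; then AcOH/THF/H2O, rt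
Reagents that add atoms: tert-butyldimethylsilyl chloride, CC(C)(C)[Si](C)(C)Cl
Why: Silylation of phenol and acid; the labile silyl ester of 11 is hydrolysed by aqueous acetic acid while the aryl silyl ether survives.

Step 7
Reactants: 5 (1R,4R,2E)-1,4-bis(3,4,5-trimethoxyphenyl)but-2-ene-1,4-diol (2.5 equiv); 12 3-[3-(tert-butyldimethylsilyloxy)-4,5-dimethoxyphenyl]propanoic acid
Product: 13 (1R,2E,4R)-4-hydroxy-1,4-bis(3,4,5-trimethoxyphenyl)but-2-en-1-yl 3-[3-(tert-butyldimethylsilyloxy)-4,5-dimethoxyphenyl]propanoate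
Conditions: EDC·HCl, DMAP (cat.), CH2Cl2, 0 °C → rt; excess 5 recovered
Reagents that add atoms: none
Why: Carbodiimide/DMAP (Steglich) esterification; the excess of diol favours mono-acylation statistically, the two hydroxyls are homotopic so only one mono-ester can form, and no stereocentre is touched.

Step 8
Reactants: 13 (1R,2E,4R)-4-hydroxy-1,4-bis(3,4,5-trimethoxyphenyl)but-2-en-1-yl 3-[3-(tert-butyldimethylsilyloxy)-4,5-dimethoxyphenyl]propanoate
Product: 17 (3S,4R,5R)-3-{[3-(tert-butyldimethylsilyloxy)-4,5-dimethoxyphenyl]methyl}-4-[(E)-2-(3,4,5-trimethoxyphenyl)ethenyl]-5-(3,4,5-trimethoxyphenyl)oxolan-2-one, via bis-silyl Z-ketene acetal 14 (not isolated), via rearranged bis-silyl ester 15 (not isolated), via hydroxy acid 16 (not isolated)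
Conditions: LiN(iPr)2 (2.3 equiv), THF/DMPU (4:1), −78 °C; Me3SiCl (2.6 equiv), −78 °C → rt; then 1 M HCl, THF, rt, same flask
Reagents that add atoms: none
Why: Two equivalents of LiN(iPr)2 give the lithium alkoxide and, in THF/DMPU, the (Z)-ester enolate; Me3SiCl traps both, and ketene acetal 14 undergoes a suprafacial [3,3] shift through a chair in which the aryl group on the breaking C–O carbon and the CH2Ar side chain are both equatorial, forming C3–C4 and an (E)-styryl group (15). The closest known reaction type is the Ireland–Claisen rearrangement of secondary (E)-allylic propanoates with 1,3-chirality transfer, followed by acid lactonisation of a γ-hydroxy acid. The acid quench removes both trimethylsilyl groups, and the C2 hydroxyl of 16 closes the only ring by 5-exo-trig acyl substitution at the carboxyl carbon (O1–C5), with retention at C2. C3 is controlled by the sacrificed (R)-carbinol, whose equatorial aryl group fixes the alkene face that is attacked and places the styryl group trans to the C2 aryl group; C4 is controlled by the (Z)-ketene acetal geometry, which places the arylmethyl group cis to the styryl group. The step needs (Z)-selective enolisation, chair over boat, and O-silylation of the free hydroxyl rather than acyl transfer; DMPU, the (E)-alkene with its equatorial preferences, and the trans double bond that keeps the alkoxide away from the ester should secure these. Because the diol is C2-symmetric, it does not matter which carbinol was acylated, so the carbinol that survives is always the (R)-configured C2.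

Step 9
Reactants: 17 (3S,4R,5R)-3-{[3-(tert-butyldimethylsilyloxy)-4,5-dimethoxyphenyl]methyl}-4-[(E)-2-(3,4,5-trimethoxyphenyl)ethenyl]-5-(3,4,5-trimethoxyphenyl)oxolan-2-one
Product: 18 (3S,4R,5R)-3-{[3-(tert-butyldimethylsilyloxy)-4,5-dimethoxyphenyl]methyl}-4-[(E)-2-(3,4,5-trimethoxyphenyl)ethenyl]-5-(3,4,5-trimethoxyphenyl)oxolan-2-ol (anomer mixture)
Conditions: iBu2AlH (1.2 equiv), CH2Cl2, −78 °C; aq. potassium sodium tartrate
Reagents that add atoms: none
Why: Low-temperature DIBAL-H half-reduction of a γ-lactone stops at the aluminium hemiacetal; the O1–C5 bond made in step 8 and all three stereocentres are retained.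

Step 10
Reactants: 18 (3S,4R,5R)-3-{[3-(tert-butyldimethylsilyloxy)-4,5-dimethoxyphenyl]methyl}-4-[(E)-2-(3,4,5-trimethoxyphenyl)ethenyl]-5-(3,4,5-trimethoxyphenyl)oxolan-2-ol
Product: 19 (2R,3R,4S)-4-{[3-(tert-butyldimethylsilyloxy)-4,5-dimethoxyphenyl]methyl}-2-(3,4,5-trimethoxyphenyl)-3-[(E)-2-(3,4,5-trimethoxyphenyl)ethenyl]oxolane
Conditions: Et3SiH (3 equiv), BF3·OEt2 (1.5 equiv), CH2Cl2, −78 → −40 °C
Reagents that add atoms: none
Why: Ionic reductive deoxygenation: BF3 ionises the lactol to the C5 oxocarbenium ion, which Et3SiH reduces to the ring CH2; at low temperature this non-benzylic ion should form far more easily than a cation at C2, so the C2 configuration should hold.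

Step 11
Reactants: 19 (2R,3R,4S)-4-{[3-(tert-butyldimethylsilyloxy)-4,5-dimethoxyphenyl]methyl}-2-(3,4,5-trimethoxyphenyl)-3-[(E)-2-(3,4,5-trimethoxyphenyl)ethenyl]oxolane
Product: 21 [(2R,3S,4S)-4-{[3-(tert-butyldimethylsilyloxy)-4,5-dimethoxyphenyl]methyl}-2-(3,4,5-trimethoxyphenyl)oxolan-3-yl]methanol, via aldehyde 20 (not isolated)
Conditions: O3, CH2Cl2/MeOH, −78 °C, to the end-point of a Sudan Red indicator; then NaBH4, −78 → 0 °C
Reagents that add atoms: ozone, [O-][O+]=O
Why: Ozonolysis with reductive work-up: the styryl C=C should react with ozone much faster than the alkoxyarenes, and borohydride reduces the C3 aldehyde 20 in the flask before it can epimerise or eliminate O1, unveiling the hydroxymethyl group with C3 intact.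

Step 12
Reactants: 21 [(2R,3S,4S)-4-{[3-(tert-butyldimethylsilyloxy)-4,5-dimethoxyphenyl]methyl}-2-(3,4,5-trimethoxyphenyl)oxolan-3-yl]methanol
Product: 22 [(2R,3S,4S)-4-[(3-hydroxy-4,5-dimethoxyphenyl)methyl]-2-(3,4,5-trimethoxyphenyl)oxolan-3-yl]methanol (target)
Conditions: Bu4NF, THF, 0 °C; aqueous work-up
Reagents that add atoms: none
Why: Fluoride-induced cleavage of the aryl silyl ether; no other group reacts.

**Compound list**

1 | 3,4,5-trimethoxybenzaldehyde | COc1cc(C=O)cc(OC)c1OC | starting material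
2 | vinylmagnesium bromide | C=C[Mg]Br | starting material
3 | rac-1-(3,4,5-trimethoxyphenyl)prop-2-en-1-ol | C=CC(O)c1cc(OC)c(OC)c(OC)c1 | intermediate
4 | (R)-1-(3,4,5-trimethoxyphenyl)prop-2-en-1-ol | O[C@H](C=C)c1cc(OC)c(OC)c(OC)c1 | intermediate
5 | (1R,4R,2E)-1,4-bis(3,4,5-trimethoxyphenyl)but-2-ene-1,4-diol | O[C@H](/C=C/[C@@H](O)c1cc(OC)c(OC)c(OC)c1)c1cc(OC)c(OC)c(OC)c1 | intermediate
6 | 3-hydroxy-4,5-dimethoxybenzaldehyde | COc1cc(C=O)cc(O)c1OC | starting material
7 | malonic acid | OC(=O)CC(=O)O | starting material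
8 | 2-[(3-hydroxy-4,5-dimethoxyphenyl)methylidene]propanedioic acid (not isolated) | COc1cc(C=C(C(=O)O)C(=O)O)cc(O)c1OC | intermediate
9 | (E)-3-(3-hydroxy-4,5-dimethoxyphenyl)prop-2-enoic acid | COc1cc(/C=C/C(=O)O)cc(O)c1OC | intermediate
10 | 3-(3-hydroxy-4,5-dimethoxyphenyl)propanoic acid | COc1cc(CCC(=O)O)cc(O)c1OC | intermediate
11 | tert-butyldimethylsilyl 3-[3-(tert-butyldimethylsilyloxy)-4,5-dimethoxyphenyl]propanoate (not isolated) | COc1cc(CCC(=O)O[Si](C)(C)C(C)(C)C)cc(O[Si](C)(C)C(C)(C)C)c1OC | intermediate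
12 | 3-[3-(tert-butyldimethylsilyloxy)-4,5-dimethoxyphenyl]propanoic acid | COc1cc(CCC(=O)O)cc(O[Si](C)(C)C(C)(C)C)c1OC | intermediate
13 | (1R,2E,4R)-4-hydroxy-1,4-bis(3,4,5-trimethoxyphenyl)but-2-en-1-yl 3-[3-(tert-butyldimethylsilyloxy)-4,5-dimethoxyphenyl]propanoate | COc1cc(CCC(=O)O[C@H](/C=C/[C@@H](O)c2cc(OC)c(OC)c(OC)c2)c2cc(OC)c(OC)c(OC)c2)cc(O[Si](C)(C)C(C)(C)C)c1OC | intermediate
14 | bis(trimethylsilyl) (Z)-ketene acetal of 13: O-silyl cis to the arylmethyl group, C4 hydroxyl as trimethylsilyl ether (not isolated) | COc1cc(C/C=C(\O[Si](C)(C)C)O[C@H](/C=C/[C@@H](O[Si](C)(C)C)c2cc(OC)c(OC)c(OC)c2)c2cc(OC)c(OC)c(OC)c2)cc(O[Si](C)(C)C(C)(C)C)c1OC | intermediate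
15 | trimethylsilyl (2S,3R,4E)-2-{[3-(tert-butyldimethylsilyloxy)-4,5-dimethoxyphenyl]methyl}-5-(3,4,5-trimethoxyphenyl)-3-[(R)-(3,4,5-trimethoxyphenyl)(trimethylsilyloxy)methyl]pent-4-enoate (not isolated) | COc1cc(C[C@@H]([C@@H](/C=C/c2cc(OC)c(OC)c(OC)c2)[C@@H](O[Si](C)(C)C)c2cc(OC)c(OC)c(OC)c2)C(=O)O[Si](C)(C)C)cc(O[Si](C)(C)C(C)(C)C)c1OC | intermediate
16 | (2S,3R,4E)-2-{[3-(tert-butyldimethylsilyloxy)-4,5-dimethoxyphenyl]methyl}-3-[(R)-hydroxy(3,4,5-trimethoxyphenyl)methyl]-5-(3,4,5-trimethoxyphenyl)pent-4-enoic acid (not isolated) | COc1cc(C[C@@H]([C@@H](/C=C/c2cc(OC)c(OC)c(OC)c2)[C@@H](O)c2cc(OC)c(OC)c(OC)c2)C(=O)O)cc(O[Si](C)(C)C(C)(C)C)c1OC | intermediate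
17 | (3S,4R,5R)-3-{[3-(tert-butyldimethylsilyloxy)-4,5-dimethoxyphenyl]methyl}-4-[(E)-2-(3,4,5-trimethoxyphenyl)ethenyl]-5-(3,4,5-trimethoxyphenyl)oxolan-2-one | COc1cc(C[C@@H]2C(=O)O[C@@H](c3cc(OC)c(OC)c(OC)c3)[C@@H]2/C=C/c4cc(OC)c(OC)c(OC)c4)cc(O[Si](C)(C)C(C)(C)C)c1OC | intermediate
18 | (3S,4R,5R)-3-{[3-(tert-butyldimethylsilyloxy)-4,5-dimethoxyphenyl]methyl}-4-[(E)-2-(3,4,5-trimethoxyphenyl)ethenyl]-5-(3,4,5-trimethoxyphenyl)oxolan-2-ol, anomer mixture | COc1cc(C[C@@H]2C(O)O[C@@H](c3cc(OC)c(OC)c(OC)c3)[C@@H]2/C=C/c4cc(OC)c(OC)c(OC)c4)cc(O[Si](C)(C)C(C)(C)C)c1OC | intermediate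
19 | (2R,3R,4S)-4-{[3-(tert-butyldimethylsilyloxy)-4,5-dimethoxyphenyl]methyl}-2-(3,4,5-trimethoxyphenyl)-3-[(E)-2-(3,4,5-trimethoxyphenyl)ethenyl]oxolane | COc1cc(C[C@@H]2CO[C@@H](c3cc(OC)c(OC)c(OC)c3)[C@@H]2/C=C/c4cc(OC)c(OC)c(OC)c4)cc(O[Si](C)(C)C(C)(C)C)c1OC | intermediate
20 | (2R,3R,4S)-4-{[3-(tert-butyldimethylsilyloxy)-4,5-dimethoxyphenyl]methyl}-2-(3,4,5-trimethoxyphenyl)oxolane-3-carbaldehyde (not isolated) | COc1cc(C[C@@H]2CO[C@@H](c3cc(OC)c(OC)c(OC)c3)[C@@H]2C=O)cc(O[Si](C)(C)C(C)(C)C)c1OC | intermediate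
21 | [(2R,3S,4S)-4-{[3-(tert-butyldimethylsilyloxy)-4,5-dimethoxyphenyl]methyl}-2-(3,4,5-trimethoxyphenyl)oxolan-3-yl]methanol | COc1cc(C[C@@H]2CO[C@@H](c3cc(OC)c(OC)c(OC)c3)[C@@H]2CO)cc(O[Si](C)(C)C(C)(C)C)c1OC | intermediate
22 | [(2R,3S,4S)-4-[(3-hydroxy-4,5-dimethoxyphenyl)methyl]-2-(3,4,5-trimethoxyphenyl)oxolan-3-yl]methanol | COc1cc(C[C@@H]2CO[C@@H](c3cc(OC)c(OC)c(OC)c3)[C@@H]2CO)cc(O)c1OC | target

**Totals and risks**

Total step count: 12. Longest linear sequence: 9 steps (1, 2, 3, 7, 8, 9, 10, 11, 12); steps 4–6 make the acid branch, which joins at step 7.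

Steps most likely to fail:

Step 8. The (Z)-enolate geometry may erode next to the lithium alkoxide, or the chair preference may be incomplete; either would put the arylmethyl group on the wrong face at C4. The fallback sets out from 13 and returns at 17. The rearrangement is run under the most dependable enolisation mode (LiN(iPr)2, THF without DMPU, Me3SiCl, same acid quench), whose (E)-ketene acetal should give the C4-epimeric lactone (3R,4R,5R)-3-{[3-(tert-butyldimethylsilyloxy)-4,5-dimethoxyphenyl]methyl}-4-[(E)-2-(3,4,5-trimethoxyphenyl)ethenyl]-5-(3,4,5-trimethoxyphenyl)oxolan-2-one F1. C4 is then set by substrate control instead of enolate geometry: deprotonation of F1 (LiN(iPr)2, THF, −78 °C) and kinetic protonation of the planar lactone enolate by 2,6-di-tert-butyl-4-methylphenol from the face opposite the neighbouring styryl group should give 17.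

Step 3. Ruthenium hydride species may isomerise the free secondary allylic alcohol to the aryl ethyl ketone, and the homodimerisation may stall. The fallback sets out from 4 and 12 and returns at 13, replacing steps 3 and 7. Alcohol 4 is first esterified with 12 (EDC·HCl, DMAP, CH2Cl2) to (R)-1-(3,4,5-trimethoxyphenyl)prop-2-en-1-yl 3-[3-(tert-butyldimethylsilyloxy)-4,5-dimethoxyphenyl]propanoate F2, which has no free carbinol and cannot isomerise to a ketone. Cross-metathesis of F2 with an excess of 4 (same ruthenium catalyst) should then give 13 directly; any homodimer 5 formed alongside can be fed into step 7.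

Step 11. Ozone may attack the three electron-rich arenes, and over-oxidation may compete with clean cleavage of the styryl group. The fallback sets out from 19 and returns at 21. Osmium-catalysed dihydroxylation (K2OsO2(OH)4 cat., N-methylmorpholine N-oxide, acetone/H2O) gives 1-[(2R,4S)-4-{[3-(tert-butyldimethylsilyloxy)-4,5-dimethoxyphenyl]methyl}-2-(3,4,5-trimethoxyphenyl)oxolan-3-yl]-2-(3,4,5-trimethoxyphenyl)ethane-1,2-diol F3 (mixture at the two new carbinols, C3 as in 19). NaIO4 (THF/pH 7 buffer, 0 °C) cleaves the glycol, and NaBH4 added to the same flask reduces aldehyde 20 at once to 21.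

Further compounds
F1 | step 8 | (3R,4R,5R)-3-{[3-(tert-butyldimethylsilyloxy)-4,5-dimethoxyphenyl]methyl}-4-[(E)-2-(3,4,5-trimethoxyphenyl)ethenyl]-5-(3,4,5-trimethoxyphenyl)oxolan-2-one | COc1cc(C[C@H]2C(=O)O[C@@H](c3cc(OC)c(OC)c(OC)c3)[C@@H]2/C=C/c4cc(OC)c(OC)c(OC)c4)cc(O[Si](C)(C)C(C)(C)C)c1OC
F2 | step 3 | (R)-1-(3,4,5-trimethoxyphenyl)prop-2-en-1-yl 3-[3-(tert-butyldimethylsilyloxy)-4,5-dimethoxyphenyl]propanoate | COc1cc(CCC(=O)O[C@H](C=C)c2cc(OC)c(OC)c(OC)c2)cc(O[Si](C)(C)C(C)(C)C)c1OC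
F3 | step 11 | 1-[(2R,4S)-4-{[3-(tert-butyldimethylsilyloxy)-4,5-dimethoxyphenyl]methyl}-2-(3,4,5-trimethoxyphenyl)oxolan-3-yl]-2-(3,4,5-trimethoxyphenyl)ethane-1,2-diol | COc1cc(C[C@@H]2CO[C@@H](c3cc(OC)c(OC)c(OC)c3)[C@@H]2C(O)C(O)c4cc(OC)c(OC)c(OC)c4)cc(O[Si](C)(C)C(C)(C)C)c1OC
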